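## Retrosynthetic overview

1. The ten-membered carbocycle is closed last, by ring-closing metathesis forming the (4Z) C4=C5 bond between a C6-vinyl group and the C4-isopropenyl group of a fully functionalised seco-diene.
2. The seco-diene comes from a Ni/Cr-mediated C9–C10 coupling of an East aldehyde (C5–C9, C11–C13) with a West (Z)-alkenyl iodide (C1–C4, C10, C14, C15); C9 is then set by oxidation to the enone and Felkin reduction, and C14 is oxidised late to the methyl ester.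
3. The O8 ester comes from (2R,3R)-epoxyangelic acid (third fragment, Sharpless epoxidation of angelyl alcohol), attached by Yamaguchi esterification.
4. East fragment: Evans syn-aldol (C6, C7), hydroxyl-directed anti-reduction (C8), lactonisation, α-methylenation. West fragment: Sharpless epoxidation of a (Z)-dienol gives the cis-vinyl-oxirane.
5. Ring order: the two oxiranes (inside the fragments), then the γ-lactone, then the ten-membered ring.

Assumption: locants C1–C15 in the comments are the germacrane locants of the target (lactone oxygen on C6, acyloxy on C8, hydroxyl on C9, ester carbon C14), and minor enantiomers from the two Sharpless steps are removed as diastereomers after the fragments are joined.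

## Route

Step 1
Reactants: 1 2-methylbut-1-en-3-yne
Product: 3 4-methylpent-4-en-2-yn-1-ol, via lithium acetylide 2 (not isolated)
Conditions: n-BuLi, THF, −78 °C; (CH2O)n, −78 °C to rt; H2O
Reagents that add atoms: formaldehyde (from paraformaldehyde), C=O
Why: Deprotonation of the terminal alkyne and 1,2-addition of the acetylide to formaldehyde (acetylide hydroxymethylation) gives the propargylic alcohol, with no stereocentre formed.

Step 2
Reactants: 3 4-methylpent-4-en-2-yn-1-ol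
Product: 4 (2Z)-4-methylpenta-2,4-dien-1-ol
Conditions: H2 (1 atm), Pd/CaCO3 poisoned with Pb(OAc)2, quinoline, EtOAc, rt
Reagents that add atoms: none
Why: Lindlar semi-hydrogenation is a syn addition that stops at the alkene, so the conjugated enyne gives the (Z)-allylic alcohol needed for a cis-oxirane.

Step 3
Reactants: 4 (2Z)-4-methylpenta-2,4-dien-1-ol
Product: 5 [(2R,3S)-3-(prop-1-en-2-yl)oxiran-2-yl]methanol
Conditions: Ti(OiPr)4 (10 mol %), D-(−)-diisopropyl tartrate (12 mol %), t-BuOOH, 4 Å MS, CH2Cl2, −20 °C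
Reagents that add atoms: tert-butyl hydroperoxide, CC(C)(C)OO
Why: Sharpless asymmetric epoxidation oxidises only the allylic-alcohol double bond of the dienol, the D-tartrate complex delivering oxygen to the face that gives the (2R,3S) oxirane, whose cis geometry comes from the Z-olefin.

Step 4
Reactants: 5 [(2R,3S)-3-(prop-1-en-2-yl)oxiran-2-yl]methanol
Product: 6 (2S,3S)-3-(prop-1-en-2-yl)oxirane-2-carbaldehyde
Conditions: TEMPO (cat.), PhI(OAc)2, CH2Cl2, rt
Reagents that add atoms: none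
Why: TEMPO/PhI(OAc)2 oxidation of the primary alcohol stops at the aldehyde under near-neutral conditions that leave the vinyl-oxirane and its configuration untouched (the descriptor at C2 changes only through CIP priority).

Step 5
Reactants: 6 (2S,3S)-3-(prop-1-en-2-yl)oxirane-2-carbaldehyde
Product: 7 methyl (2Z)-2-iodo-3-[(2R,3S)-3-(prop-1-en-2-yl)oxiran-2-yl]prop-2-enoate
Conditions: Ph3P=CHCO2Me, N-iodosuccinimide, CH2Cl2, −20 °C; then 6, rt
Reagents that add atoms: methyl (triphenylphosphoranylidene)acetate, COC(=O)C=P(c1ccccc1)(c1ccccc1)c1ccccc1; N-iodosuccinimide, O=C1CCC(=O)N1I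
Why: Wittig olefination with the stabilised α-iodo ylide puts the ester trans to the oxirane, giving the (Z)-α-iodoenoate in which iodine marks the future C10–C9 bond cis to C2.

Step 6
Reactants: 7 methyl (2Z)-2-iodo-3-[(2R,3S)-3-(prop-1-en-2-yl)oxiran-2-yl]prop-2-enoate
Product: 8 (2Z)-2-iodo-3-[(2R,3S)-3-(prop-1-en-2-yl)oxiran-2-yl]prop-2-en-1-ol
Conditions: i-Bu2AlH (2.2 equiv), CH2Cl2, −78 °C; aq. potassium sodium tartrate
Reagents that add atoms: none
Why: DIBAL-H 1,2-reduction of the enoate to the allylic alcohol at −78 °C leaves the alkenyl iodide, the olefin geometry and the oxirane intact.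

Step 7
Reactants: 8 (2Z)-2-iodo-3-[(2R,3S)-3-(prop-1-en-2-yl)oxiran-2-yl]prop-2-en-1-ol
Product: 9 (2R,3S)-2-{(1Z)-2-iodo-3-[(4-methoxyphenyl)methoxy]prop-1-en-1-yl}-3-(prop-1-en-2-yl)oxirane
Conditions: NaH, 4-MeOC6H4CH2Cl, n-Bu4NI (cat.), THF/DMF, 0 °C to rt
Reagents that add atoms: 4-methoxybenzyl chloride, COc1ccc(CCl)cc1
Why: Williamson etherification masks the C14 alcohol as a PMB ether that survives the chromium, oxidation and hydride steps and is later removed by DDQ.

Step 8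
Reactants: 10 angelic acid
Product: 11 (2Z)-2-methylbut-2-en-1-ol
Conditions: LiAlH4, Et2O, 0 °C to rt; H2O
Reagents that add atoms: none
Why: LiAlH4 reduction of the carboxylic acid by 1,2-hydride delivery gives the allylic alcohol with retention of the Z-olefin.

Step 9
Reactants: 11 (2Z)-2-methylbut-2-en-1-ol
Product: 12 [(2S,3R)-2,3-dimethyloxiran-2-yl]methanol
Conditions: Ti(OiPr)4 (10 mol %), L-(+)-diisopropyl tartrate (12 mol %), t-BuOOH, 4 Å MS, CH2Cl2, −20 °C
Reagents that add atoms: tert-butyl hydroperoxide, CC(C)(C)OO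
Why: Sharpless asymmetric epoxidation with the L-tartrate ligand delivers oxygen to the face that gives the (2S,3R) epoxy alcohol, the Z-olefin fixing the two methyl groups trans on the oxirane.

Step 10
Reactants: 12 [(2S,3R)-2,3-dimethyloxiran-2-yl]methanol
Product: 13 (2R,3R)-2,3-dimethyloxirane-2-carboxylic acid
Conditions: RuCl3 (2 mol %), NaIO4, CCl4/MeCN/H2O, rt
Reagents that add atoms: water, O
Why: Sharpless RuCl3/NaIO4 oxidation (RuO4 formed in situ) takes the primary alcohol through the aldehyde hydrate to the acid without opening the trisubstituted oxirane, the change from 2S to 2R being a CIP priority change only.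

Step 11
Reactants: 14 4-(tert-butoxy)-4-oxobutanoic acid; 15 (4S)-4-benzyl-1,3-oxazolidin-2-one
Product: 17 tert-butyl 4-[(4S)-4-benzyl-2-oxo-1,3-oxazolidin-3-yl]-4-oxobutanoate, via mixed pivalic anhydride 16 (not isolated)
Conditions: t-BuCOCl, Et3N, THF, −20 °C; then 15, LiCl, −20 °C to rt
Reagents that add atoms: none
Why: N-Acylation of the Evans oxazolidinone through the pivaloyl mixed anhydride (LiCl/Et3N variant) occurs at the less hindered succinyl carbonyl.

Step 12
Reactants: 17 tert-butyl 4-[(4S)-4-benzyl-2-oxo-1,3-oxazolidin-3-yl]-4-oxobutanoate; 18 acrolein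
Product: 20 tert-butyl (3S,4R)-3-[(4S)-4-benzyl-2-oxo-1,3-oxazolidine-3-carbonyl]-4-hydroxyhex-5-enoate, via boron enolate 19 (not isolated)
Conditions: n-Bu2BOTf, i-Pr2NEt, CH2Cl2, −78 to 0 °C; 18, −78 to 0 °C; then pH 7 buffer, MeOH, 30% H2O2, 0 °C
Reagents that add atoms: none
Why: Evans boron syn-aldol, in which the (Z)-enolate of the imide (the ester is not enolised) adds to acrolein through a Zimmerman–Traxler chair on the face away from the benzyl group, sets C7 (S) and C6 (R) in the syn relationship that becomes the trans-lactone.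

Step 13
Reactants: 20 tert-butyl (3S,4R)-3-[(4S)-4-benzyl-2-oxo-1,3-oxazolidine-3-carbonyl]-4-hydroxyhex-5-enoate
Product: 21 tert-butyl (3S,4R)-4-hydroxy-3-[methoxy(methyl)carbamoyl]hex-5-enoate
Conditions: MeNH(OMe)·HCl, AlMe3, CH2Cl2, −15 to 0 °C; aq. potassium sodium tartrate
Reagents that add atoms: N,O-dimethylhydroxylamine hydrochloride, CNOC.Cl
Why: Aluminium-amide transamination of the β-hydroxy imide (Weinreb amide formation) is assisted by the aluminium alkoxide, leaves the tert-butyl ester alone and releases the auxiliary without touching C6 or C7.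

Step 14
Reactants: 21 tert-butyl (3S,4R)-4-hydroxy-3-[methoxy(methyl)carbamoyl]hex-5-enoate
Product: 22 tert-butyl (3S,4R)-3-(1,3-dithiane-2-carbonyl)-4-hydroxyhex-5-enoate
Conditions: 1,3-dithiane, n-BuLi, THF, −30 °C (2.5 equiv of the anion); then 21, −78 to −30 °C; H2O
Reagents that add atoms: 1,3-dithiane, C1CSCSC1
Why: Addition of 2-lithio-1,3-dithiane to the Weinreb amide stops at the ketone through the chelated tetrahedral intermediate, the dithiane being the masked C9 aldehyde.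

Step 15
Reactants: 22 tert-butyl (3S,4R)-3-(1,3-dithiane-2-carbonyl)-4-hydroxyhex-5-enoate
Product: 23 tert-butyl (3S,4R)-3-[(S)-1,3-dithian-2-yl(hydroxy)methyl]-4-hydroxyhex-5-enoate
Conditions: Me4NBH(OAc)3, MeCN/AcOH (1:1), −30 °C
Reagents that add atoms: none
Why: Evans–Saksena hydroxyl-directed reduction delivers hydride intramolecularly from the O6-bound acetoxyborohydride through a chair transition state and gives the 1,3-anti diol, that is the (S) carbinol at C8.

Step 16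
Reactants: 23 tert-butyl (3S,4R)-3-[(S)-1,3-dithian-2-yl(hydroxy)methyl]-4-hydroxyhex-5-enoate
Product: 24 (4R,5R)-4-[(S)-1,3-dithian-2-yl(hydroxy)methyl]-5-ethenyloxolan-2-one
Conditions: CF3CO2H/CH2Cl2 (1:4), 0 °C to rt
Reagents that add atoms: none
Why: Acidolysis of the tert-butyl ester and acid-catalysed γ-lactonisation under equilibrating conditions close on the less hindered O6 to give the trans-β,γ-disubstituted lactone, whereas closure on O8 would give the more strained cis-lactone.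

Step 17
Reactants: 24 (4R,5R)-4-[(S)-1,3-dithian-2-yl(hydroxy)methyl]-5-ethenyloxolan-2-one
Product: 25 (4S,5R)-4-[(S)-1,3-dithian-2-yl(triethylsilyloxy)methyl]-5-ethenyloxolan-2-one
Conditions: Et3SiOTf, 2,6-lutidine, CH2Cl2, −78 °C
Reagents that add atoms: triethylsilyl trifluoromethanesulfonate, CC[Si](CC)(CC)OS(=O)(=O)C(F)(F)F
Why: Silylation of the hindered secondary alcohol with the silyl triflate protects O8 through the enolate, chromium and oxidation steps (the ring descriptor changes by CIP priority only).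

Step 18
Reactants: 25 (4S,5R)-4-[(S)-1,3-dithian-2-yl(triethylsilyloxy)methyl]-5-ethenyloxolan-2-one
Product: 29 (4S,5R)-4-[(S)-1,3-dithian-2-yl(triethylsilyloxy)methyl]-5-ethenyl-3-methylideneoxolan-2-one, via lithium enolate 26 (not isolated), via Mannich base 27 (not isolated), via methiodide 28 (not isolated)
Conditions: LiN(i-Pr)2, THF, −78 °C; CH2=NMe2+ I−, −78 °C to rt; then MeI (3 equiv), MeOH, rt; then aq. NaHCO3, CH2Cl2
Reagents that add atoms: N,N-dimethylmethyleneiminium iodide (Eschenmoser's salt), C=[N+](C)C.[I-]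
Why: α-Methylenation of the lactone by Mannich aminomethylation of the lithium enolate, N-methylation (much faster than S-methylation of the dithiane) and base-induced Hofmann-type elimination gives the exocyclic olefin.

Step 19
Reactants: 29 (4S,5R)-4-[(S)-1,3-dithian-2-yl(triethylsilyloxy)methyl]-5-ethenyl-3-methylideneoxolan-2-one
Product: 30 (2S)-2-[(2R,3S)-2-ethenyl-4-methylidene-5-oxooxolan-3-yl]-2-(triethylsilyloxy)acetaldehyde
Conditions: MeI, CaCO3, MeCN/H2O (9:1), 45 °C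
Reagents that add atoms: water, O
Why: Alkylative hydrolysis of the dithioacetal (S-methylation, then hydrolysis of the sulfonium) unmasks the C9 aldehyde under buffered conditions that the silyl ether and the α-methylene lactone survive.

Step 20
Reactants: 30 (2S)-2-[(2R,3S)-2-ethenyl-4-methylidene-5-oxooxolan-3-yl]-2-(triethylsilyloxy)acetaldehyde; 9 (2R,3S)-2-{(1Z)-2-iodo-3-[(4-methoxyphenyl)methoxy]prop-1-en-1-yl}-3-(prop-1-en-2-yl)oxirane
Product: 31 (4S,5R)-5-ethenyl-4-[(1S,3Z)-2-hydroxy-3-{[(4-methoxyphenyl)methoxy]methyl}-4-[(2R,3S)-3-(prop-1-en-2-yl)oxiran-2-yl]-1-(triethylsilyloxy)but-3-en-1-yl]-3-methylideneoxolan-2-one (both C9 epimers)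
Conditions: CrCl2 (6 equiv), NiCl2 (2 mol %), 9 (1.5 equiv), DMSO/THF, rt
Reagents that add atoms: none
Why: Nozaki–Hiyama–Kishi coupling adds the alkenylchromium (formed via nickel insertion into the C–I bond) only to the aldehyde with retention of olefin geometry, and the two C9 epimers formed are converged in the next step.

Step 21
Reactants: 31 (C9 epimers)
Product: 32 (4S,5R)-5-ethenyl-4-[(1S,3Z)-3-{[(4-methoxyphenyl)methoxy]methyl}-2-oxo-4-[(2R,3S)-3-(prop-1-en-2-yl)oxiran-2-yl]-1-(triethylsilyloxy)but-3-en-1-yl]-3-methylideneoxolan-2-one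
Conditions: Dess–Martin periodinane, NaHCO3, CH2Cl2, 0 °C to rt
Reagents that add atoms: none
Why: Dess–Martin oxidation of the allylic alcohol mixture gives a single enone, erasing the unselective C9 centre.

Step 22
Reactants: 32 (TES-protected enone)
Product: 33 (4R,5R)-5-ethenyl-4-[(1S,3Z)-1-hydroxy-3-{[(4-methoxyphenyl)methoxy]methyl}-2-oxo-4-[(2R,3S)-3-(prop-1-en-2-yl)oxiran-2-yl]but-3-en-1-yl]-3-methylideneoxolan-2-one
Conditions: HF·pyridine, pyridine, THF, 0 °C
Reagents that add atoms: none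
Why: Fluoride-mediated desilylation of the secondary TES ether under pyridine-buffered conditions frees O8 while the PMB ether and both oxiranes survive (ring descriptor changes by CIP priority only).

Step 23
Reactants: 33 (α-hydroxy enone); 13 (2R,3R)-2,3-dimethyloxirane-2-carboxylic acid
Product: 35 (1S,3Z)-1-[(2R,3S)-2-ethenyl-4-methylidene-5-oxooxolan-3-yl]-3-{[(4-methoxyphenyl)methoxy]methyl}-2-oxo-4-[(2R,3S)-3-(prop-1-en-2-yl)oxiran-2-yl]but-3-en-1-yl (2R,3R)-2,3-dimethyloxirane-2-carboxylate, via mixed trichlorobenzoic anhydride 34 (not isolated)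
Conditions: 2,4,6-Cl3C6H2COCl, Et3N, THF, rt; then 33, DMAP, toluene, 0 °C to rt
Reagents that add atoms: none
Why: Yamaguchi esterification acylates the α-ketol O8 with the hindered epoxy acid through its mixed anhydride under DMAP catalysis, the C9 ketone serving as the protecting group for O9 and no stereocentre being touched.

Step 24
Reactants: 35 (α-acyloxy enone)
Product: 36 (1S,2S,3Z)-1-[(2R,3S)-2-ethenyl-4-methylidene-5-oxooxolan-3-yl]-2-hydroxy-3-{[(4-methoxyphenyl)methoxy]methyl}-4-[(2R,3S)-3-(prop-1-en-2-yl)oxiran-2-yl]but-3-en-1-yl (2R,3R)-2,3-dimethyloxirane-2-carboxylate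
Conditions: NaBH4, CeCl3·7H2O, MeOH, −78 °C
Reagents that add atoms: none
Why: Luche 1,2-reduction of the enone proceeds by Felkin–Anh attack anti to the α-acyloxy group to give the 8,9-syn (9S) allylic alcohol, CeCl3 suppressing conjugate reduction of the enone and the α-methylene lactone.

Step 25
Reactants: 36 (PMB ether)
Product: 37 (1S,2S,3Z)-1-[(2R,3S)-2-ethenyl-4-methylidene-5-oxooxolan-3-yl]-2-hydroxy-3-(hydroxymethyl)-4-[(2R,3S)-3-(prop-1-en-2-yl)oxiran-2-yl]but-3-en-1-yl (2R,3R)-2,3-dimethyloxirane-2-carboxylate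
Conditions: DDQ, CH2Cl2/pH 7 buffer (10:1), 0 °C
Reagents that add atoms: none
Why: Oxidative PMB cleavage by DDQ through the benzylic oxocarbenium ion frees the primary allylic alcohol at C14 under neutral conditions.

Step 26
Reactants: 37 (C14 alcohol)
Product: 39 (2E)-2-[(1S,2S)-2-{[(2R,3R)-2,3-dimethyloxirane-2-carbonyl]oxy}-2-[(2R,3S)-2-ethenyl-4-methylidene-5-oxooxolan-3-yl]-1-hydroxyethyl]-3-[(2R,3S)-3-(prop-1-en-2-yl)oxiran-2-yl]prop-2-enoic acid, via enal 38 (not isolated)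
Conditions: TEMPO (cat.), PhI(OAc)2, CH2Cl2, rt; then NaClO2, NaH2PO4, 2-methylbut-2-ene, t-BuOH/H2O, 0 °C to rt
Reagents that add atoms: sodium chlorite, [Na+].[O-]Cl=O
Why: TEMPO/PhI(OAc)2 oxidises only the primary allylic alcohol to the enal, and Pinnick oxidation then gives the acid without olefin isomerisation (the E label reflects CIP priority, C2 stays cis to C9).

Step 27
Reactants: 39 (C14 acid)
Product: 40 methyl (2E)-2-[(1S,2S)-2-{[(2R,3R)-2,3-dimethyloxirane-2-carbonyl]oxy}-2-[(2R,3S)-2-ethenyl-4-methylidene-5-oxooxolan-3-yl]-1-hydroxyethyl]-3-[(2R,3S)-3-(prop-1-en-2-yl)oxiran-2-yl]prop-2-enoate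
Conditions: MeI, KHCO3, DMF, rt
Reagents that add atoms: iodomethane, CI
Why: SN2 O-methylation of the potassium carboxylate gives the methyl ester under conditions too mild to alkylate the C9 hydroxyl or open the oxiranes.

Step 28
Reactants: 40 (seco-diene)
Product: 41 CNP0291485.1 (target)
Conditions: RuCl2(=CH-C6H4-2-O-i-Pr)(H2IMes) (Hoveyda–Grubbs second-generation catalyst, 20 mol %), toluene (1 mM), 70 °C
Reagents that add atoms: none
Why: Ring-closing metathesis between the vinyl and isopropenyl groups forms the ten-membered ring with the kinetically and conformationally favoured cis (4Z) trisubstituted olefin, the electron-poor α-methylene and enoate olefins staying out of the reaction.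

## Compound list

1 | 2-methylbut-1-en-3-yne | C=C(C)C#C | starting material
2 | (3-methylbut-3-en-1-yn-1-yl)lithium | [Li]C#CC(C)=C | intermediate
3 | 4-methylpent-4-en-2-yn-1-ol | OCC#CC(C)=C | intermediate
4 | (2Z)-4-methylpenta-2,4-dien-1-ol | OC/C=C\C(C)=C | intermediate
5 | [(2R,3S)-3-(prop-1-en-2-yl)oxiran-2-yl]methanol | C=C(C)[C@@H]1O[C@@H]1CO | intermediate
6 | (2S,3S)-3-(prop-1-en-2-yl)oxirane-2-carbaldehyde | C=C(C)[C@@H]1O[C@@H]1C=O | intermediate
7 | methyl (2Z)-2-iodo-3-[(2R,3S)-3-(prop-1-en-2-yl)oxiran-2-yl]prop-2-enoate | C=C(C)[C@@H]1O[C@@H]1/C=C(\I)C(=O)OC | intermediate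
8 | (2Z)-2-iodo-3-[(2R,3S)-3-(prop-1-en-2-yl)oxiran-2-yl]prop-2-en-1-ol | C=C(C)[C@@H]1O[C@@H]1/C=C(\I)CO | intermediate
9 | (2R,3S)-2-{(1Z)-2-iodo-3-[(4-methoxyphenyl)methoxy]prop-1-en-1-yl}-3-(prop-1-en-2-yl)oxirane (West fragment) | C=C(C)[C@@H]1O[C@@H]1/C=C(\I)COCc1ccc(OC)cc1 | intermediate
10 | angelic acid, (2Z)-2-methylbut-2-enoic acid | C/C=C(/C)C(=O)O | starting material
11 | (2Z)-2-methylbut-2-en-1-ol | C/C=C(/C)CO | intermediate
12 | [(2S,3R)-2,3-dimethyloxiran-2-yl]methanol | OC[C@]1(C)O[C@@H]1C | intermediate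
13 | (2R,3R)-2,3-dimethyloxirane-2-carboxylic acid (acid fragment) | OC(=O)[C@]1(C)O[C@@H]1C | intermediate
14 | 4-(tert-butoxy)-4-oxobutanoic acid | CC(C)(C)OC(=O)CCC(=O)O | starting material
15 | (4S)-4-benzyl-1,3-oxazolidin-2-one | O=C1N[C@@H](Cc2ccccc2)CO1 | starting material
16 | 4-(tert-butoxy)-4-oxobutanoic 2,2-dimethylpropanoic anhydride | CC(C)(C)OC(=O)CCC(=O)OC(=O)C(C)(C)C | intermediate
17 | tert-butyl 4-[(4S)-4-benzyl-2-oxo-1,3-oxazolidin-3-yl]-4-oxobutanoate | CC(C)(C)OC(=O)CCC(=O)N1[C@@H](Cc2ccccc2)COC1=O | intermediate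
18 | acrolein (prop-2-enal) | C=CC=O | starting material
19 | tert-butyl (3Z)-4-[(4S)-4-benzyl-2-oxo-1,3-oxazolidin-3-yl]-4-[(dibutylboranyl)oxy]but-3-enoate | CCCCB(CCCC)O/C(=C\CC(=O)OC(C)(C)C)N1[C@@H](Cc2ccccc2)COC1=O | intermediate
20 | tert-butyl (3S,4R)-3-[(4S)-4-benzyl-2-oxo-1,3-oxazolidine-3-carbonyl]-4-hydroxyhex-5-enoate | C=C[C@@H](O)[C@H](CC(=O)OC(C)(C)C)C(=O)N1[C@@H](Cc2ccccc2)COC1=O | intermediate
21 | tert-butyl (3S,4R)-4-hydroxy-3-[methoxy(methyl)carbamoyl]hex-5-enoate | C=C[C@@H](O)[C@H](CC(=O)OC(C)(C)C)C(=O)N(C)OC | intermediate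
22 | tert-butyl (3S,4R)-3-(1,3-dithiane-2-carbonyl)-4-hydroxyhex-5-enoate | C=C[C@@H](O)[C@H](CC(=O)OC(C)(C)C)C(=O)C1SCCCS1 | intermediate
23 | tert-butyl (3S,4R)-3-[(S)-1,3-dithian-2-yl(hydroxy)methyl]-4-hydroxyhex-5-enoate | C=C[C@@H](O)[C@H](CC(=O)OC(C)(C)C)[C@H](O)C1SCCCS1 | intermediate
24 | (4R,5R)-4-[(S)-1,3-dithian-2-yl(hydroxy)methyl]-5-ethenyloxolan-2-one | C=C[C@H]1OC(=O)C[C@@H]1[C@H](O)C2SCCCS2 | intermediate
25 | (4S,5R)-4-[(S)-1,3-dithian-2-yl(triethylsilyloxy)methyl]-5-ethenyloxolan-2-one | C=C[C@H]1OC(=O)C[C@@H]1[C@H](O[Si](CC)(CC)CC)C2SCCCS2 | intermediate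
26 | lithium enolate of 25 (O-lithio ketene acetal, C11=C12) | C=C[C@H]1OC(O[Li])=C[C@@H]1[C@H](O[Si](CC)(CC)CC)C2SCCCS2 | intermediate
27 | 3-[(dimethylamino)methyl] derivative of 25 (Mannich base, C11 epimers) | C=C[C@H]1OC(=O)C(CN(C)C)[C@@H]1[C@H](O[Si](CC)(CC)CC)C2SCCCS2 | intermediate
28 | N,N,N-trimethylammonium iodide of 27 | C=C[C@H]1OC(=O)C(C[N+](C)(C)C)[C@@H]1[C@H](O[Si](CC)(CC)CC)C2SCCCS2.[I-] | intermediate
29 | (4S,5R)-4-[(S)-1,3-dithian-2-yl(triethylsilyloxy)methyl]-5-ethenyl-3-methylideneoxolan-2-one | C=C[C@H]1OC(=O)C(=C)[C@@H]1[C@H](O[Si](CC)(CC)CC)C2SCCCS2 | intermediate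
30 | (2S)-2-[(2R,3S)-2-ethenyl-4-methylidene-5-oxooxolan-3-yl]-2-(triethylsilyloxy)acetaldehyde (East fragment) | C=C[C@H]1OC(=O)C(=C)[C@@H]1[C@H](O[Si](CC)(CC)CC)C=O | intermediate
31 | (4S,5R)-5-ethenyl-4-[(1S,3Z)-2-hydroxy-3-{[(4-methoxyphenyl)methoxy]methyl}-4-[(2R,3S)-3-(prop-1-en-2-yl)oxiran-2-yl]-1-(triethylsilyloxy)but-3-en-1-yl]-3-methylideneoxolan-2-one, both C9 epimers | C=C[C@H]1OC(=O)C(=C)[C@@H]1[C@H](O[Si](CC)(CC)CC)C(O)C(/COCc2ccc(OC)cc2)=C\[C@H]3O[C@H]3C(C)=C | intermediate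
32 | (4S,5R)-5-ethenyl-4-[(1S,3Z)-3-{[(4-methoxyphenyl)methoxy]methyl}-2-oxo-4-[(2R,3S)-3-(prop-1-en-2-yl)oxiran-2-yl]-1-(triethylsilyloxy)but-3-en-1-yl]-3-methylideneoxolan-2-one | C=C[C@H]1OC(=O)C(=C)[C@@H]1[C@H](O[Si](CC)(CC)CC)C(=O)C(/COCc2ccc(OC)cc2)=C\[C@H]3O[C@H]3C(C)=C | intermediate
33 | (4R,5R)-5-ethenyl-4-[(1S,3Z)-1-hydroxy-3-{[(4-methoxyphenyl)methoxy]methyl}-2-oxo-4-[(2R,3S)-3-(prop-1-en-2-yl)oxiran-2-yl]but-3-en-1-yl]-3-methylideneoxolan-2-one | C=C[C@H]1OC(=O)C(=C)[C@@H]1[C@H](O)C(=O)C(/COCc2ccc(OC)cc2)=C\[C@H]3O[C@H]3C(C)=C | intermediate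
34 | (2R,3R)-2,3-dimethyloxirane-2-carboxylic 2,4,6-trichlorobenzoic anhydride | O=C(OC(=O)c1c(Cl)cc(Cl)cc1Cl)[C@]2(C)O[C@@H]2C | intermediate
35 | (1S,3Z)-1-[(2R,3S)-2-ethenyl-4-methylidene-5-oxooxolan-3-yl]-3-{[(4-methoxyphenyl)methoxy]methyl}-2-oxo-4-[(2R,3S)-3-(prop-1-en-2-yl)oxiran-2-yl]but-3-en-1-yl (2R,3R)-2,3-dimethyloxirane-2-carboxylate | C=C[C@H]1OC(=O)C(=C)[C@@H]1[C@H](OC(=O)[C@]2(C)O[C@@H]2C)C(=O)C(/COCc3ccc(OC)cc3)=C\[C@H]4O[C@H]4C(C)=C | intermediate
36 | (1S,2S,3Z)-1-[(2R,3S)-2-ethenyl-4-methylidene-5-oxooxolan-3-yl]-2-hydroxy-3-{[(4-methoxyphenyl)methoxy]methyl}-4-[(2R,3S)-3-(prop-1-en-2-yl)oxiran-2-yl]but-3-en-1-yl (2R,3R)-2,3-dimethyloxirane-2-carboxylate | C=C[C@H]1OC(=O)C(=C)[C@@H]1[C@H](OC(=O)[C@]2(C)O[C@@H]2C)[C@@H](O)C(/COCc3ccc(OC)cc3)=C\[C@H]4O[C@H]4C(C)=C | intermediate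
37 | (1S,2S,3Z)-1-[(2R,3S)-2-ethenyl-4-methylidene-5-oxooxolan-3-yl]-2-hydroxy-3-(hydroxymethyl)-4-[(2R,3S)-3-(prop-1-en-2-yl)oxiran-2-yl]but-3-en-1-yl (2R,3R)-2,3-dimethyloxirane-2-carboxylate | C=C[C@H]1OC(=O)C(=C)[C@@H]1[C@H](OC(=O)[C@]2(C)O[C@@H]2C)[C@@H](O)C(/CO)=C\[C@H]3O[C@H]3C(C)=C | intermediate
38 | (1S,2S,3E)-1-[(2R,3S)-2-ethenyl-4-methylidene-5-oxooxolan-3-yl]-3-formyl-2-hydroxy-4-[(2R,3S)-3-(prop-1-en-2-yl)oxiran-2-yl]but-3-en-1-yl (2R,3R)-2,3-dimethyloxirane-2-carboxylate | C=C[C@H]1OC(=O)C(=C)[C@@H]1[C@H](OC(=O)[C@]2(C)O[C@@H]2C)[C@@H](O)C(/C=O)=C\[C@H]3O[C@H]3C(C)=C | intermediate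
39 | (2E)-2-[(1S,2S)-2-{[(2R,3R)-2,3-dimethyloxirane-2-carbonyl]oxy}-2-[(2R,3S)-2-ethenyl-4-methylidene-5-oxooxolan-3-yl]-1-hydroxyethyl]-3-[(2R,3S)-3-(prop-1-en-2-yl)oxiran-2-yl]prop-2-enoic acid | C=C[C@H]1OC(=O)C(=C)[C@@H]1[C@H](OC(=O)[C@]2(C)O[C@@H]2C)[C@@H](O)C(/C(=O)O)=C\[C@H]3O[C@H]3C(C)=C | intermediate
40 | methyl (2E)-2-[(1S,2S)-2-{[(2R,3R)-2,3-dimethyloxirane-2-carbonyl]oxy}-2-[(2R,3S)-2-ethenyl-4-methylidene-5-oxooxolan-3-yl]-1-hydroxyethyl]-3-[(2R,3S)-3-(prop-1-en-2-yl)oxiran-2-yl]prop-2-enoate | C=C[C@H]1OC(=O)C(=C)[C@@H]1[C@H](OC(=O)[C@]2(C)O[C@@H]2C)[C@@H](O)C(/C(=O)OC)=C\[C@H]3O[C@H]3C(C)=C | intermediate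
41 | CNP0291485.1: methyl ester of 2,3-epoxy-8-[(2R,3R)-2,3-epoxy-2-methylbutanoyloxy]-9-hydroxygermacra-1(10)E,4Z,11(13)-trien-6,12-olid-14-oic acid, (2R,3S,6R,7S,8S,9S) | C=C1C(=O)O[C@@H]2/C=C(/C)[C@@H]3O[C@@H]3/C=C(/C(=O)OC)[C@H](O)[C@@H](OC(=O)[C@]3(C)O[C@@H]3C)[C@@H]12 | target

## Step count and risks

Total step count: 28. Longest linear sequence: 18 steps (steps 11–28, from 14 and 15 through the East fragment to 41). The West branch is 7 steps before the union and the acid branch is 3.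

The three steps most likely to fail:

Step 28 (ring closure). The metathesis must form a trisubstituted olefin in a ten-membered ring next to an oxirane. Oligomerisation or a thermal Cope rearrangement of the cis-dialkenyl-oxirane could win. Fallback: close the ring before the C14 oxidation, on a triene whose 1(10)-olefin is not an enoate. Setting out from 36, the same ruthenium carbene (toluene, 1 mM, 60 °C) gives macrocyclic PMB ether F1. DDQ then gives macrocyclic allylic alcohol F2. TEMPO/PhI(OAc)2 gives macrocyclic enal F3, which NaClO2 oxidises to macrocyclic acid F4. MeI/KHCO3 returns to the route at 41.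

Step 16 (lactonisation). The β-hydroxy dithiane and the allylic alcohol may not tolerate CF3CO2H, and closure on O8 can compete with closure on O6. Fallback: non-acidic ester cleavage followed by base-mediated translactonisation. Setting out from 23, Me3SiOTf/2,6-lutidine and a citric-acid work-up give dihydroxy acid F5. EDC·HCl/DMAP closes it under kinetic control to 24 together with O8-lactone regioisomer F6. Catalytic DBU in CH2Cl2 then equilibrates F6 by intramolecular transesterification to the more stable trans-lactone, returning at 24.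

Step 20 (fragment union). The hindered trisubstituted alkenyl iodide may react slowly, and divalent chromium may attack the vinyl-oxirane. Fallback: halogen–lithium exchange in place of the Ni/Cr chemistry. Setting out from 9, t-BuLi (2 equiv) in Et2O at −100 °C gives alkenyllithium F7 with retention of olefin geometry. F7 adds to aldehyde 30 at −100 °C faster than to the lactone, returning at 31.

## Further compounds

F1 | step 28 | macrocyclic PMB ether (skeleton of 41 with CH2OCH2C6H4-4-OMe on C10 in place of CO2Me) | C=C1C(=O)O[C@@H]2/C=C(/C)[C@@H]3O[C@@H]3/C=C(/COCc4ccc(OC)cc4)[C@H](O)[C@@H](OC(=O)[C@]5(C)O[C@@H]5C)[C@@H]12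
F2 | step 28 | macrocyclic allylic alcohol (skeleton of 41 with CH2OH on C10) | C=C1C(=O)O[C@@H]2/C=C(/C)[C@@H]3O[C@@H]3/C=C(/CO)[C@H](O)[C@@H](OC(=O)[C@]4(C)O[C@@H]4C)[C@@H]12
F3 | step 28 | macrocyclic enal (skeleton of 41 with CHO on C10) | C=C1C(=O)O[C@@H]2/C=C(/C)[C@@H]3O[C@@H]3/C=C(/C=O)[C@H](O)[C@@H](OC(=O)[C@]4(C)O[C@@H]4C)[C@@H]12
F4 | step 28 | macrocyclic acid (free C14 acid of 41) | C=C1C(=O)O[C@@H]2/C=C(/C)[C@@H]3O[C@@H]3/C=C(/C(=O)O)[C@H](O)[C@@H](OC(=O)[C@]4(C)O[C@@H]4C)[C@@H]12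
F5 | step 16 | (3S,4R)-3-[(S)-1,3-dithian-2-yl(hydroxy)methyl]-4-hydroxyhex-5-enoic acid | C=C[C@@H](O)[C@H](CC(=O)O)[C@H](O)C1SCCCS1
F6 | step 16 | (4S,5S)-5-(1,3-dithian-2-yl)-4-[(1R)-1-hydroxyprop-2-en-1-yl]oxolan-2-one | C=C[C@@H](O)[C@@H]1CC(=O)O[C@@H]1C2SCCCS2
F7 | step 20 | {(1E)-3-[(4-methoxyphenyl)methoxy]-1-[(2R,3S)-3-(prop-1-en-2-yl)oxiran-2-yl]prop-1-en-2-yl}lithium | C=C(C)[C@@H]1O[C@@H]1/C=C(\[Li])COCc1ccc(OC)cc1
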